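I cannot trap substrate that the second reagent has already turned into side product.

    substrate + partner → open intermediate (k1 = 1.3 M⁻¹ min⁻¹)
    second reagent + open intermediate → target (k2 = 0.056 M⁻¹ min⁻¹)
    substrate + second reagent → side product (k3 = 1.5 M⁻¹ min⁻¹)
    target ⇌ isomer of the product (K4 = 2.5, k4 = 0.27 min⁻¹)
    open intermediate + capture agent → trapped intermediate (k5 = 2.5 M⁻¹ min⁻¹)
    target → over-reaction product (k6 = 1.6 × 10⁻⁵ min⁻¹)

substrate 0.050 M; partner 0.0750 M; second reagent 0.0900 M (in portions, 3); capture agent 0.0500 M; time 12 h; the portions of second reagent follow each other after 6.0 min, the first at the start

* at 12 h, what has stopped the reaction, if anything has (forward and back rates have come level / the partner has run out first / it is still moving / the second reagent has run out first / all of the substrate has reacted)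
* trapped intermediate at 12 h, in percent of the substrate charged
* amount of target if the flask were left three thousand times as long, in percent of the substrate charged

- the reaction counts as stopped when no species that holds the substrate changes by six tenths of a point or more over the second half of the time
- run time (flask): 12 h

The substrate forks: with the partner it makes open intermediate, and with the second reagent it makes side product. My measure is the fork ratio, the rate constant times [partner] on the first branch over the rate constant times [second reagent] on the other, both at full charge, a selectivity factor: 0.722. With one portion in, [second reagent] is a third of that charge, so the ratio starts at 2.17 and drifts down as portions arrive. These two ratios reckon to a first-branch share of 68.4 % at the start and 41.9 % at full charges. The substrate's opening half-life is 4.86 min against 6.0 min between portions, so it lives through the drift, and I take the midpoint, 55.2 %.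

The open intermediate then forks again, and capture takes 96.1 % of it at full charges.

Which numbers must be good? A factor of two on the fork ratio moves the trapped yield by 14 percentage points, so both fork rate constants, the partner and the second reagent matter. The same error on the second reagent's attack on the open intermediate moves it by 2 points. The isomer equilibrium and the over-reaction act downstream and do not touch the trapped yield. The over-reaction serves the long question: the target's half-life by that step alone, 30 d, is longer than 12 h, but the long standing outlasts it, so I expect the target to drain away. The substrate is the limiting reagent, and its half-life by the side reaction alone, with the whole charge of second reagent counted as there at once, 0.086 h, is shorter than 12 h, so I expect it to be consumed. My trapped yield is 53.0 %.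

The forecast says all of the substrate has reacted, 55 % and 0 %, holding that “the excess capture agent outcompetes the second reagent”. My yield is lower than its figure.

The flask gives all of the substrate has reacted, 54.8 % and 0 %.

The side reaction is the main reason why the trapped yield falls short: the same run without it holds 91.1 % of trapped intermediate against 54.8 %. This flask sent 56.9 % through the first branch, between my 41.9 % and 68.4 %. In the neighbour flask with 0.030 M of partner, the fork ratio falls to 0.289, and the same midpoint and capture share give 33.1 %; that flask holds 30.0 % of trapped intermediate.

The rate constants were drawn at random within sensible limits, and the outcome is calculated.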